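**Assumption and atom labels:** the target is taken exactly as drawn, i.e. (3aR,4R,6R,11aS) with a cis-fused lactone and a (2R)-2-methylbutanoate; the 4-methoxybenzyl ether of (S)-glycidol, 2-bromo-3-methylfuran and (R)-2-methylbutanoic acid are taken as catalogue chemicals. Germacranolide labels are used: C1=C2 (E), C3 ketone, C4(Me)=C5 (Z), C6 lactone O–CH, C7 ring fusion, C8 ester carbon, C9 CH2, C10 carbinol, C11–C13 methylene-lactone carbons.

## Retrosynthetic overview

1. The C8 ester is put on last, because an acyloxy group at C8 would be lost by 1,4-elimination from the allyl-metal intermediate; C8 and C10 travel as triethylsilyl (TES) ethers.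
2. The C6–C7 bond is made by an electrochemical, chromium-catalysed intramolecular allylation of the C6 aldehyde by a 2-(bromomethyl)enoate. The ten-membered carbocycle closes first, the γ-lactone (O6–C12) second, in the same flask.
3. The (Z)-ene-dione (C3 ketone, C4=C5, C6 aldehyde) is unmasked from a 2-alkenyl-3-methylfuran by singlet-oxygen photooxygenation.
4. The bromomethyl enoate comes from the C7 aldehyde (Baylis–Hillman, then SN2′ bromide); the furan is joined at C2–C3 by a Heck reaction on a vinyl carbinol.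
5. C10 is set by chelation-controlled vinyl addition to a β-hydroxy methyl ketone whose C8 centre comes from (S)-glycidol; C6 and C7 follow from C8 in the ring closure.

## Route

Step 1
Reactants: 1 (R)-2-{[(4-methoxybenzyl)oxy]methyl}oxirane; 2 vinylmagnesium bromide
Product: 3 (R)-1-[(4-methoxybenzyl)oxy]pent-4-en-2-ol
Conditions: CH2=CHMgBr (1.5 equiv), CuI (10 mol%), THF, −40 → −20 °C; aq. NH4Cl
Reagents that add atoms: vinylmagnesium bromide, C=C[Mg]Br
Why: Copper-catalysed Grignard opening of the terminal epoxide (SN2 at the unsubstituted carbon) joins C9 to the future C10/C14 unit and leaves the purchased C8 stereocentre untouched.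

Step 2
Reactants: 3 (R)-1-[(4-methoxybenzyl)oxy]pent-4-en-2-ol
Product: 4 (R)-4-hydroxy-5-[(4-methoxybenzyl)oxy]pentan-2-one
Conditions: PdCl2 (10 mol%), CuCl (1 equiv), O2 (1 atm), DMF/H2O 7:1, 25 °C
Reagents that add atoms: water, O
Why: Tsuji–Wacker oxidation puts the oxygen on the internal alkene carbon (Markovnikov), turning the allyl group into the C10 methyl ketone without touching C8.

Step 3
Reactants: 4 (R)-4-hydroxy-5-[(4-methoxybenzyl)oxy]pentan-2-one; 2 vinylmagnesium bromide
Product: 6 (2R,4R)-1-[(4-methoxybenzyl)oxy]-4-methyl-2,4-bis[(triethylsilyl)oxy]hex-5-ene, via diol 5 (not isolated)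
Conditions: MgBr2·OEt2 (1.5 equiv), CH2Cl2, −78 °C; CH2=CHMgBr (3 equiv, THF), −78 °C, 2 h; then Et3SiOTf (4 equiv), 2,6-lutidine (5 equiv), −78 → 0 °C
Reagents that add atoms: vinylmagnesium bromide, C=C[Mg]Br; triethylsilyl trifluoromethanesulfonate, CC[Si](CC)(CC)OS(=O)(=O)C(F)(F)F
Why: Chelation-controlled Grignard addition (Cram-chelate 1,3-induction): the C8 magnesium alkoxide and the ketone form a six-membered chelate with the C7 branch equatorial, vinyl enters axially anti to that branch to give the 1,3-anti diol (new C10 centre, C4 of 6, R), and the dialkoxide is silylated in the same flask.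

Step 4
Reactants: 6 (2R,4R)-1-[(4-methoxybenzyl)oxy]-4-methyl-2,4-bis[(triethylsilyl)oxy]hex-5-ene
Product: 7 (2R,4R)-4-methyl-2,4-bis[(triethylsilyl)oxy]hex-5-en-1-ol
Conditions: DDQ (1.3 equiv), CH2Cl2/pH 7 buffer 10:1, 0 °C
Reagents that add atoms: none
Why: Oxidative cleavage of the 4-methoxybenzyl ether by DDQ (benzylic hydride abstraction, then hydrolysis) frees only the primary alcohol; the silyl ethers and the terminal alkene are inert, and the minor C10 epimer is removed here by chromatography.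

Step 5
Reactants: 7 (2R,4R)-4-methyl-2,4-bis[(triethylsilyl)oxy]hex-5-en-1-ol; 8 2-bromo-3-methylfuran
Product: 9 (2R,4R,5E)-4-methyl-6-(3-methylfuran-2-yl)-2,4-bis[(triethylsilyl)oxy]hex-5-en-1-ol
Conditions: Pd(OAc)2 (5 mol%), P(o-tol)3 (10 mol%), Et3N (2 equiv), MeCN, 80 °C
Reagents that add atoms: 2-bromo-3-methylfuran, Cc1ccoc1Br
Why: Mizoroki–Heck coupling: the furyl–palladium species adds to the unhindered CH2 terminus and β-hydride elimination, possible only away from the fully substituted C10, gives the E C1=C2 alkene and the C2–C3 bond.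

Step 6
Reactants: 9 (2R,4R,5E)-4-methyl-6-(3-methylfuran-2-yl)-2,4-bis[(triethylsilyl)oxy]hex-5-en-1-ol
Product: 10 (2R,4R,5E)-4-methyl-6-(3-methylfuran-2-yl)-2,4-bis[(triethylsilyl)oxy]hex-5-enal
Conditions: Dess–Martin periodinane (1.3 equiv), pyridine (3 equiv), CH2Cl2, 0 → 25 °C
Reagents that add atoms: none
Why: Dess–Martin oxidation gives the α-silyloxy aldehyde (C7) under non-basic conditions, so C8 does not epimerise.

Step 7
Reactants: 10 (2R,4R,5E)-4-methyl-6-(3-methylfuran-2-yl)-2,4-bis[(triethylsilyl)oxy]hex-5-enal; 11 methyl acrylate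
Product: 12 methyl (3RS,4R,6R,7E)-3-hydroxy-6-methyl-2-methylidene-8-(3-methylfuran-2-yl)-4,6-bis[(triethylsilyl)oxy]oct-7-enoate
Conditions: methyl acrylate (5 equiv), DABCO (1.0 equiv), MeOH, 25 °C, 2–4 d
Reagents that add atoms: methyl acrylate, C=CC(=O)OC
Why: Morita–Baylis–Hillman reaction (DABCO adds to the acrylate, the ammonium enolate adds to the aldehyde, then elimination) installs C11–C13; the new C7 carbinol centre forms as a mixture and is erased in step 8.

Step 8
Reactants: 12 methyl (3RS,4R,6R,7E)-3-hydroxy-6-methyl-2-methylidene-8-(3-methylfuran-2-yl)-4,6-bis[(triethylsilyl)oxy]oct-7-enoate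
Product: 14 methyl (2Z,4R,6R,7E)-2-(bromomethyl)-6-methyl-8-(3-methylfuran-2-yl)-4,6-bis[(triethylsilyl)oxy]octa-2,7-dienoate, via allylic mesylate 13 (not isolated)
Conditions: MsCl (1.3 equiv), Et3N (2 equiv), CH2Cl2, −40 °C; then LiBr (5 equiv), THF, −40 → 0 °C
Reagents that add atoms: lithium bromide, [Li+].[Br-]
Why: Mesylation of the allylic alcohol followed by SN2′ attack of bromide at C13 gives the thermodynamically preferred (Z)-2-(bromomethyl)enoate (C8 cis to CH2Br) and removes the C7 stereocentre.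

Step 9
Reactants: 14 methyl (2Z,4R,6R,7E)-2-(bromomethyl)-6-methyl-8-(3-methylfuran-2-yl)-4,6-bis[(triethylsilyl)oxy]octa-2,7-dienoate
Product: 16 methyl (2Z,4R,6R,7E,10Z)-2-(bromomethyl)-6,10-dimethyl-9,12-dioxo-4,6-bis[(triethylsilyl)oxy]dodeca-2,7,10-trienoate, via furan endoperoxide 15 (not isolated)
Conditions: O2, methylene blue (1 mol%), 630 nm LED, CH2Cl2, −78 °C; then Me2S (1.5 equiv), −78 → −30 °C; cold silica plug, used at once
Reagents that add atoms: dioxygen, O=O
Why: Photosensitised singlet-oxygen [4+2] cycloaddition to the furan and reduction of the endoperoxide by Me2S unmask the C3 ketone and the C6 aldehyde, and the ring origin fixes the C4=C5 alkene as Z.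

Step 10
Reactants: 16 methyl (2Z,4R,6R,7E,10Z)-2-(bromomethyl)-6,10-dimethyl-9,12-dioxo-4,6-bis[(triethylsilyl)oxy]dodeca-2,7,10-trienoate
Product: 19 (3aR,4R,6R,7E,10Z,11aS)-4,6-dihydroxy-6,10-dimethyl-3-methylidene-3a,4,5,6-tetrahydrocyclodeca[b]furan-2,9(3H,11aH)-dione, via seco hydroxy ester 17 (not isolated), via silylated lactone 18 (not isolated)
Conditions: undivided cell, Al anode, Ni-foam cathode, CrCl2 (20 mol%), (C5H5)2ZrCl2 (1.2 equiv), LiCl (0.1 M), DMF, 25 °C, constant current 2 mA (about 2.3 F/mol), 16 added by syringe pump over 10 h (2 mM final); then 1 M HCl/THF, 25 °C, 2 h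
Reagents that add atoms: none
Why: Proposed new method: a chromium-catalysed electroreductive Nozaki–Hiyama–Kishi allylation used to close a ten-membered carbocycle onto a (Z)-4-oxo-enal; trivalent chromium is reduced at the cathode to divalent chromium (the Al anode supplies the electrons, the zirconocene dichloride frees chromium from the product alkoxide), two divalent chromium ions convert the allylic bromide into a 2-(methoxycarbonyl)allyl chromium species that keeps C8 cis to CH2Cr, and this adds through C7 to the aldehyde in a closed six-membered chair (C8 axial, C5 equatorial) to give the C6/C7 syn adduct and hence the cis-fused lactone, while the C8 centre (its H eclipsing the alkene, its C9 branch anti to the forming bond, the silyloxy group outside) directs the aldehyde to the face that gives (6S,7R); the C3 ketone cannot compete because its attack would need a trans alkene in a seven-membered ring, the silyl ether at C8 cannot leave, and the low steady-state divalent chromium concentration plus slow addition hold back dimerisation and ene-dione reduction; the closest known reactions are the intermolecular electrochemical Nozaki–Hiyama–Kishi coupling and the stoichiometric CrCl2-mediated intramolecular Barbier lactonisation that closes germacranolide rings; the HCl treatment then removes both TES groups and completes lactonisation.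

Step 11
Reactants: 19 (3aR,4R,6R,7E,10Z,11aS)-4,6-dihydroxy-6,10-dimethyl-3-methylidene-3a,4,5,6-tetrahydrocyclodeca[b]furan-2,9(3H,11aH)-dione; 20 (R)-2-methylbutanoic acid
Product: 21 (3aR,4R,6R,7E,10Z,11aS)-6-hydroxy-6,10-dimethyl-3-methylidene-2,9-dioxo-2,3,3a,4,5,6,9,11a-octahydrocyclodeca[b]furan-4-yl (2R)-2-methylbutanoate
Conditions: 20 (1.5 equiv), DCC (1.5 equiv), DMAP (0.2 equiv), CH2Cl2, 0 → 25 °C
Reagents that add atoms: (R)-2-methylbutanoic acid, CC[C@@H](C)C(=O)O
Why: Steglich esterification acylates the secondary C8 hydroxyl selectively over the tertiary C10 hydroxyl, and the side-chain stereocentre is purchased in 20.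

## Compound list

1 | (R)-2-{[(4-methoxybenzyl)oxy]methyl}oxirane (4-methoxybenzyl ether of (S)-glycidol) | COc1ccc(COC[C@H]2CO2)cc1 | starting material
2 | vinylmagnesium bromide | C=C[Mg]Br | starting material
3 | (R)-1-[(4-methoxybenzyl)oxy]pent-4-en-2-ol | C=CC[C@@H](O)COCc1ccc(OC)cc1 | intermediate
4 | (R)-4-hydroxy-5-[(4-methoxybenzyl)oxy]pentan-2-one | CC(=O)C[C@@H](O)COCc1ccc(OC)cc1 | intermediate
5 | (2R,4R)-1-[(4-methoxybenzyl)oxy]-4-methylhex-5-ene-2,4-diol (present as its bis(bromomagnesium) alkoxide, not isolated) | C=C[C@](C)(O)C[C@@H](O)COCc1ccc(OC)cc1 | intermediate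
6 | (2R,4R)-1-[(4-methoxybenzyl)oxy]-4-methyl-2,4-bis[(triethylsilyl)oxy]hex-5-ene | C=C[C@](C)(O[Si](CC)(CC)CC)C[C@@H](O[Si](CC)(CC)CC)COCc1ccc(OC)cc1 | intermediate
7 | (2R,4R)-4-methyl-2,4-bis[(triethylsilyl)oxy]hex-5-en-1-ol | C=C[C@](C)(O[Si](CC)(CC)CC)C[C@@H](O[Si](CC)(CC)CC)CO | intermediate
8 | 2-bromo-3-methylfuran | Cc1ccoc1Br | starting material
9 | (2R,4R,5E)-4-methyl-6-(3-methylfuran-2-yl)-2,4-bis[(triethylsilyl)oxy]hex-5-en-1-ol | Cc1ccoc1/C=C/[C@](C)(O[Si](CC)(CC)CC)C[C@@H](O[Si](CC)(CC)CC)CO | intermediate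
10 | (2R,4R,5E)-4-methyl-6-(3-methylfuran-2-yl)-2,4-bis[(triethylsilyl)oxy]hex-5-enal | Cc1ccoc1/C=C/[C@](C)(O[Si](CC)(CC)CC)C[C@@H](O[Si](CC)(CC)CC)C=O | intermediate
11 | methyl acrylate | C=CC(=O)OC | starting material
12 | methyl (3RS,4R,6R,7E)-3-hydroxy-6-methyl-2-methylidene-8-(3-methylfuran-2-yl)-4,6-bis[(triethylsilyl)oxy]oct-7-enoate (both C3 epimers) | Cc1ccoc1/C=C/[C@](C)(O[Si](CC)(CC)CC)C[C@@H](O[Si](CC)(CC)CC)C(O)C(=C)C(=O)OC | intermediate
13 | 3-O-methanesulfonate of 12 (not isolated) | Cc1ccoc1/C=C/[C@](C)(O[Si](CC)(CC)CC)C[C@@H](O[Si](CC)(CC)CC)C(OS(C)(=O)=O)C(=C)C(=O)OC | intermediate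
14 | methyl (2Z,4R,6R,7E)-2-(bromomethyl)-6-methyl-8-(3-methylfuran-2-yl)-4,6-bis[(triethylsilyl)oxy]octa-2,7-dienoate | Cc1ccoc1/C=C/[C@](C)(O[Si](CC)(CC)CC)C[C@@H](O[Si](CC)(CC)CC)/C=C(\CBr)C(=O)OC | intermediate
15 | 2,3,7-trioxabicyclo[2.2.1]hept-5-ene endoperoxide of the furan ring of 14 (both bridgehead epimers, not isolated) | CC1=CC2OOC1(O2)/C=C/[C@](C)(O[Si](CC)(CC)CC)C[C@@H](O[Si](CC)(CC)CC)/C=C(\CBr)C(=O)OC | intermediate
16 | methyl (2Z,4R,6R,7E,10Z)-2-(bromomethyl)-6,10-dimethyl-9,12-dioxo-4,6-bis[(triethylsilyl)oxy]dodeca-2,7,10-trienoate | O=C/C=C(/C)C(=O)/C=C/[C@](C)(O[Si](CC)(CC)CC)C[C@@H](O[Si](CC)(CC)CC)/C=C(\CBr)C(=O)OC | intermediate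
17 | methyl 2-[(1S,2S,3Z,6E,8R,10R)-2-hydroxy-4,8-dimethyl-5-oxo-8,10-bis(triethylsilyloxy)cyclodeca-3,6-dien-1-yl]prop-2-enoate (not isolated) | COC(=O)C(=C)[C@H]1[C@@H](O)/C=C(/C)C(=O)/C=C/[C@](C)(O[Si](CC)(CC)CC)C[C@H]1O[Si](CC)(CC)CC | intermediate
18 | (3aS,4R,6R,7E,10Z,11aS)-6,10-dimethyl-3-methylidene-4,6-bis[(triethylsilyl)oxy]-3a,4,5,6-tetrahydrocyclodeca[b]furan-2,9(3H,11aH)-dione (not isolated) | C=C1C(=O)O[C@H]2/C=C(/C)C(=O)/C=C/[C@](C)(O[Si](CC)(CC)CC)C[C@@H](O[Si](CC)(CC)CC)[C@@H]12 | intermediate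
19 | (3aR,4R,6R,7E,10Z,11aS)-4,6-dihydroxy-6,10-dimethyl-3-methylidene-3a,4,5,6-tetrahydrocyclodeca[b]furan-2,9(3H,11aH)-dione | C=C1C(=O)O[C@H]2/C=C(/C)C(=O)/C=C/[C@](C)(O)C[C@@H](O)[C@@H]12 | intermediate
20 | (R)-2-methylbutanoic acid | CC[C@@H](C)C(=O)O | starting material
21 | (3aR,4R,6R,7E,10Z,11aS)-6-hydroxy-6,10-dimethyl-3-methylidene-2,9-dioxo-2,3,3a,4,5,6,9,11a-octahydrocyclodeca[b]furan-4-yl (2R)-2-methylbutanoate | C=C1C(=O)O[C@H]2/C=C(/C)C(=O)/C=C/[C@](C)(O)C[C@@H](OC(=O)[C@H](C)CC)[C@@H]12 | target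

## Step count and risks

Total step count: 11. Longest linear sequence: 11 steps (1 → 21).

**Step 10 (the proposed new ring closure).** It can fail through oligomerisation, through reduction or Z-to-E isomerisation of the ene-dione by divalent chromium, or by giving the other cis-lactone face. The facial sense at C7 rests on a model, not a precedent, and the fallback shares that uncertainty. The fallback sets out from 14 and comes back at 18. B2pin2 with Pd2(dba)3 (zerovalent palladium, 2.5 mol%) in THF at 50 °C turns the bromide into the primary allylboronate methyl (2E,4R,6R,7E)-6-methyl-8-(3-methylfuran-2-yl)-2-[(4,4,5,5-tetramethyl-1,3,2-dioxaborolan-2-yl)methyl]-4,6-bis[(triethylsilyl)oxy]octa-2,7-dienoate F1 (same alkene geometry as 14). The photooxygenation of step 9 then gives the ene-dione aldehyde methyl (2E,4R,6R,7E,10Z)-6,10-dimethyl-9,12-dioxo-2-[(4,4,5,5-tetramethyl-1,3,2-dioxaborolan-2-yl)methyl]-4,6-bis[(triethylsilyl)oxy]dodeca-2,7,10-trienoate F2. Warmed in toluene at 60 °C (or with Sc(OTf)3, 10 mol%, at −40 °C), F2 undergoes the known intramolecular allylboration of a 2-alkoxycarbonyl allylboronate through the same chair and lactonises to 18. The HCl/THF treatment of step 10 then gives 19. No reducing metal is present in this variant.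

**Step 3 (diastereoselectivity at C10).** A poorly organised chelate would give a mixture that is hard to separate once silylated. The fallback sets out from 4 and comes back at 6. HC≡CMgBr (3 equiv) with MgBr2·OEt2 in CH2Cl2/THF at −78 °C is a slimmer nucleophile that attacks the chelate axially with higher fidelity. It gives (2R,4R)-1-[(4-methoxybenzyl)oxy]-4-methylhex-5-yne-2,4-diol F3, which is isolated so that the minor epimer can be removed as the free diol. Semihydrogenation (H2, Pd/CaCO3 poisoned with Pb(OAc)2, quinoline, EtOAc) gives diol 5, now isolated, and Et3SiOTf/2,6-lutidine in CH2Cl2 gives 6.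

**Step 7 (Baylis–Hillman reaction on a hindered α-silyloxy aldehyde).** It may be too slow or may erode C8. The fallback sets out from 10 and comes back at 12. The lithium enolate of methyl 3-(dimethylamino)propanoate (LiN(iPr)2, THF, −78 °C) adds to 10 within minutes to give the aldol methyl (4R,6R,7E)-2-[(dimethylamino)methyl]-3-hydroxy-6-methyl-8-(3-methylfuran-2-yl)-4,6-bis[(triethylsilyl)oxy]oct-7-enoate F4. MeI in MeOH gives the corresponding trimethylammonium iodide F5, and K2CO3 at 25 °C eliminates the amine to give 12.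

## Further compounds

F1 | step 10 | methyl (2E,4R,6R,7E)-6-methyl-8-(3-methylfuran-2-yl)-2-[(4,4,5,5-tetramethyl-1,3,2-dioxaborolan-2-yl)methyl]-4,6-bis[(triethylsilyl)oxy]octa-2,7-dienoate | Cc1ccoc1/C=C/[C@](C)(O[Si](CC)(CC)CC)C[C@@H](O[Si](CC)(CC)CC)/C=C(\CB1OC(C)(C)C(C)(C)O1)C(=O)OC
F2 | step 10 | methyl (2E,4R,6R,7E,10Z)-6,10-dimethyl-9,12-dioxo-2-[(4,4,5,5-tetramethyl-1,3,2-dioxaborolan-2-yl)methyl]-4,6-bis[(triethylsilyl)oxy]dodeca-2,7,10-trienoate | O=C/C=C(/C)C(=O)/C=C/[C@](C)(O[Si](CC)(CC)CC)C[C@@H](O[Si](CC)(CC)CC)/C=C(\CB1OC(C)(C)C(C)(C)O1)C(=O)OC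
F3 | step 3 | (2R,4R)-1-[(4-methoxybenzyl)oxy]-4-methylhex-5-yne-2,4-diol | C#C[C@](C)(O)C[C@@H](O)COCc1ccc(OC)cc1
F4 | step 7 | methyl (4R,6R,7E)-2-[(dimethylamino)methyl]-3-hydroxy-6-methyl-8-(3-methylfuran-2-yl)-4,6-bis[(triethylsilyl)oxy]oct-7-enoate (C2/C3 epimers) | Cc1ccoc1/C=C/[C@](C)(O[Si](CC)(CC)CC)C[C@@H](O[Si](CC)(CC)CC)C(O)C(CN(C)C)C(=O)OC
F5 | step 7 | trimethylammonium iodide of F4 (N-methylated) | Cc1ccoc1/C=C/[C@](C)(O[Si](CC)(CC)CC)C[C@@H](O[Si](CC)(CC)CC)C(O)C(C[N+](C)(C)C)C(=O)OC.[I-]
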